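## Retrosynthetic overview

1. Last bond: Sonogashira coupling of a ring vinyl iodide (C1–I) with the side-chain enyne, which is built from an E-alkenyl boronate, 2,3-dibromopropene and ethynyltrimethylsilane.
2. Ring numbering used throughout: C1 (alkynyl-bearing sp2 carbon), C2 (=CH), C3 (OAc), C4 (OMe), C5 (OH), C6 (OH, next to C1); β is the face of the C5/C6 hydroxyls, α the face of the C3/C4 oxygens. Enabling feature: the four ring oxygens (3α,4α,5β,6β) have a C2 axis through the midpoints of C1=C2 and C4–C5, so cutting C4–C5 gives a C2-symmetric (2S,5S,Z)-2,5-bis(silyloxy)hex-3-enedial whose Z-alkene holds two homotopic aldehydes side by side.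
3. Key disconnection C4–C5: a one-pot double Swern oxidation/SmI2 pinacol cyclisation forms the only carbocycle, and the two conceivable cis-diols are one compound because of the C2 axis. Both carbinol centres (C3, C6) come from one catalytic event, the double asymmetric transfer hydrogenation of an ynedione made from acetylene.
4. After ring closure the cis-diol becomes the β-epoxide; the C6 hydroxyl cis to it steers methanol to C4 (trans OMe/OH, symmetry broken). The new C5/C6 cis-diol is masked as a boronate to acetylate C3, and C6 is oxidised to mark C1 for iodination, then reduced back.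
5. Order of ring formation: cyclohexene (step 6), temporary oxirane (step 7, opened in step 9); no other ring is kept.

Key step: step 6

Assumption (step 2): the alkynyl group of the ynedione is taken to play the role that the aryl group plays in aryl ketones, so the (R,R)-TsDPEN catalyst should give the (2S,5S)-diol; if the α-silyloxymethyl groups reverse the sense, the enantiomeric catalyst is used.

## Route

Step 1
Reactants: 1 acetylene; 2 2-[(tert-butyldimethylsilyl)oxy]-N-methoxy-N-methylacetamide
Product: 3 1,6-bis[(tert-butyldimethylsilyl)oxy]hex-3-yne-2,5-dione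
Conditions: EtMgBr (2.0 equiv), THF, 0 → 40 °C (ethynylenedimagnesium dibromide); 2 (2.2 equiv), 0 °C; cold aq. NaHSO4
Reagents that add atoms: none
Why: Double acylation of an alkynyl Grignard reagent with a Weinreb amide; each tetrahedral N,O-chelate survives until the acidic quench, so the ynedione is released only at work-up.

Step 2
Reactants: 3 1,6-bis[(tert-butyldimethylsilyl)oxy]hex-3-yne-2,5-dione
Product: 4 (2S,5S)-1,6-bis[(tert-butyldimethylsilyl)oxy]hex-3-yne-2,5-diol
Conditions: Ru[(R,R)-TsDPEN](p-cymene) (2 mol%), i-PrOH, 25 °C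
Reagents that add atoms: none
Why: Noyori–Ikariya asymmetric transfer hydrogenation of an ynone, run on both carbonyls in one flask; catalyst control sets both carbinol centres (the future C3 and C6) as S, and the meso diol should be the only, separable, minor isomer.

Step 3
Reactants: 4 (2S,5S)-1,6-bis[(tert-butyldimethylsilyl)oxy]hex-3-yne-2,5-diol
Product: 5 (2S,5S,3Z)-1,6-bis[(tert-butyldimethylsilyl)oxy]hex-3-ene-2,5-diol
Conditions: H2 (1 atm), Lindlar catalyst, quinoline, EtOAc, rt
Reagents that add atoms: none
Why: Lindlar semi-hydrogenation; syn addition of H2 gives the Z-alkene that becomes C1=C2 and places the two chain ends on the same side.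

Step 4
Reactants: 5 (2S,5S,3Z)-1,6-bis[(tert-butyldimethylsilyl)oxy]hex-3-ene-2,5-diol
Product: 6 (2S,5S,3Z)-1,2,5,6-tetrakis[(tert-butyldimethylsilyl)oxy]hex-3-ene
Conditions: TBSCl, imidazole, DMF, rt
Reagents that add atoms: tert-butyldimethylsilyl chloride, CC(C)(C)[Si](C)(C)Cl
Why: Standard silylation of the two secondary allylic hydroxyls; no stereocentre is touched.

Step 5
Reactants: 6 (2S,5S,3Z)-1,2,5,6-tetrakis[(tert-butyldimethylsilyl)oxy]hex-3-ene
Product: 7 (2S,5S,3Z)-2,5-bis[(tert-butyldimethylsilyl)oxy]hex-3-ene-1,6-diol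
Conditions: CSA (10 mol%), MeOH/CH2Cl2 (1:1), −10 → 0 °C
Reagents that add atoms: none
Why: Acid-catalysed methanolysis cleaves primary TBS ethers much faster than secondary ones, which frees the two terminal hydroxyls (the future C4 and C5).

Step 6
Reactants: 7 (2S,5S,3Z)-2,5-bis[(tert-butyldimethylsilyl)oxy]hex-3-ene-1,6-diol
Product: 9 3α,6β-bis[(tert-butyldimethylsilyl)oxy]cyclohex-1-ene-4β,5β-diol, via dialdehyde 8 (not isolated)
Conditions: (COCl)2, DMSO, CH2Cl2, −78 °C; i-Pr2NEt, −78 → −40 °C; then cannulated into SmI2 (5 equiv), t-BuOH (4 equiv), THF (0.01 M), −78 → −20 °C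
Reagents that add atoms: none
Why: Double Swern oxidation unveils the C2-symmetric Z-enedial 8; SmI2 reduces one aldehyde (either, they are homotopic) to a ketyl, which closes onto the second, Sm(III)-bound aldehyde (6-exo-trig radical addition to C=O, forming C4–C5), and a second electron and t-BuOH give the diolate. The closest known reaction type is the one-pot Swern/SmI2 pinacol cyclisation of carbohydrate-derived 2,5-dialkoxy-1,6-dialdehydes to inositol diols, including C2-symmetric cases in which one new hydroxyl must be syn to its neighbour. The two new stereocentres C4 and C5 are controlled by Sm(III) bridging both oxygens in the cyclic transition state, which enforces the cis-diol. The face of the diol needs no control: the 4β,5β- and 4α,5α-diols are the same compound, interconverted by the C2 axis through the midpoints of C1=C2 and C4–C5, so 9 is the only cis-diol. The selectivities needed are cis over trans coupling and ring closure over intermolecular coupling or loss of silyloxide; chelation, the Z-alkene that holds the two carbonyls together, high dilution and low temperature should secure them.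

Step 7
Reactants: 9 3α,6β-bis[(tert-butyldimethylsilyl)oxy]cyclohex-1-ene-4β,5β-diol
Product: 12 4β,5β-epoxy-3α,6β-bis[(tert-butyldimethylsilyl)oxy]cyclohex-1-ene, via cyclic orthoacetate 10 (not isolated), via trans-bromo acetate 11 (not isolated)
Conditions: MeC(OMe)3, PPTS (cat.), CH2Cl2, rt; evaporate; AcBr, CH2Cl2, 0 °C → rt; evaporate; K2CO3, MeOH, rt
Reagents that add atoms: none
Why: Kolb–Sharpless conversion of a cis-1,2-diol into its epoxide; bromide opens the acetoxonium ion with inversion and the alkoxide then displaces bromide with a second inversion at the same carbon, so the epoxide stays on the β face (cis to C6–O, trans to C3–O) whichever carbon bromide attacks.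

Step 8
Reactants: 12 4β,5β-epoxy-3α,6β-bis[(tert-butyldimethylsilyl)oxy]cyclohex-1-ene
Product: 13 4β,5β-epoxycyclohex-1-ene-3α,6β-diol
Conditions: TBAF (2.5 equiv), AcOH (2.5 equiv), THF, 0 °C → rt
Reagents that add atoms: none
Why: Fluoride desilylation, buffered with acetic acid so that the C3 alkoxide (trans to the epoxide) cannot undergo Payne migration.

Step 9
Reactants: 13 4β,5β-epoxycyclohex-1-ene-3α,6β-diol
Product: 14 4α-methoxycyclohex-1-ene-3α,5β,6β-triol
Conditions: Eu(OTf)3 (10 mol%), 2,6-di-tert-butyl-4-methylpyridine (30 mol%), MeOH (10 equiv), CH2Cl2, rt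
Reagents that add atoms: methanol, CO
Why: Eu(III)-catalysed distal-carbon methanolysis of a 2,3-epoxy alcohol; only the C6 hydroxyl (cis to the epoxide) can chelate the metal together with the epoxide oxygen, so methanol attacks C4 anti to the epoxide, which inverts C4 (OMe α, trans to the β C5–OH) and leaves C5/C6 as the only cis-1,2-diol.

Step 10
Reactants: 14 4α-methoxycyclohex-1-ene-3α,5β,6β-triol
Product: 17 3α-acetoxy-4α-methoxycyclohex-1-ene-5β,6β-diol, via phenylboronate 15 (not isolated), via acetylated phenylboronate 16 (not isolated)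
Conditions: PhB(OH)2 (1.05 equiv), pyridine, 4 Å MS, rt; Ac2O (1.5 equiv), DMAP (cat.), 0 °C; pinacol, rt
Reagents that add atoms: acetic anhydride, CC(=O)OC(C)=O
Why: Transient boronate protection; the boronic acid esterifies only the cis-1,2-diol (C5/C6), acetic anhydride acylates the remaining C3 hydroxyl, and exchange with pinacol releases the diol.

Step 11
Reactants: 17 3α-acetoxy-4α-methoxycyclohex-1-ene-5β,6β-diol
Product: 18 3α-acetoxy-5β-hydroxy-4α-methoxycyclohex-1-en-6-one
Conditions: activated MnO2 (15 equiv), CH2Cl2, rt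
Reagents that add atoms: none
Why: Allylic oxidation with MnO2; of the two free hydroxyls only the one at C6 is allylic, so the C6 ketone should form while C5–OH is kept.

Step 12
Reactants: 18 3α-acetoxy-5β-hydroxy-4α-methoxycyclohex-1-en-6-one
Product: 19 3α-acetoxy-5β-hydroxy-1-iodo-4α-methoxycyclohex-1-en-6-one
Conditions: I2 (2 equiv), pyridine/CH2Cl2 (1:1), 0 °C → rt
Reagents that add atoms: iodine, II
Why: Johnson α-iodination of an enone (pyridine adds at C2, the enolate is iodinated at C1, pyridine is lost), which marks C1, the olefinic carbon next to the former cis-diol.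

Step 13
Reactants: 19 3α-acetoxy-5β-hydroxy-1-iodo-4α-methoxycyclohex-1-en-6-one
Product: 20 3α-acetoxy-1-iodo-4α-methoxycyclohex-1-ene-5β,6β-diol
Conditions: Zn(BH4)2 (1.5 equiv), Et2O, −30 °C; aq. NH4Cl
Reagents that add atoms: none
Why: Chelation-controlled 1,2-reduction of an α'-hydroxy enone; Zn(II) bridges the C6 carbonyl and the C5 hydroxyl and hydride arrives from the side of C5–H (Cram-chelate model), which returns C6–OH to the β face, cis to C5–OH.

Step 14
Reactants: 21 (E)-2-methyl-4-(4,4,5,5-tetramethyl-1,3,2-dioxaborolan-2-yl)but-3-en-2-ol; 22 2,3-dibromoprop-1-ene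
Product: 23 (3E)-6-bromo-2-methylhepta-3,6-dien-2-ol
Conditions: Pd(PPh3)4 (5 mol%), K3PO4 (3 equiv), THF/H2O, 50 °C, 22 in excess (2 equiv)
Reagents that add atoms: none
Why: Suzuki–Miyaura allyl–alkenyl coupling; Pd(0) ionises the allylic C–Br bond far faster than it inserts into the vinylic one, the 2-bromo-π-allyl complex is symmetrical, and the alkenyl boronate transfers with retention of the E geometry.

Step 15
Reactants: 23 (3E)-6-bromo-2-methylhepta-3,6-dien-2-ol; 24 ethynyltrimethylsilane
Product: 25 (3E)-2-methyl-6-methylidene-8-(trimethylsilyl)oct-3-en-7-yn-2-ol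
Conditions: Pd(PPh3)2Cl2 (3 mol%), CuI (6 mol%), Et3N, THF, 50 °C
Reagents that add atoms: none
Why: Sonogashira coupling of the 2-bromo-1-alkene with a silyl-protected acetylene builds the 2-substituted 1,3-enyne.

Step 16
Reactants: 25 (3E)-2-methyl-6-methylidene-8-(trimethylsilyl)oct-3-en-7-yn-2-ol
Product: 26 (3E)-2-methyl-6-methylideneoct-3-en-7-yn-2-ol
Conditions: K2CO3 (0.2 equiv), MeOH, 0 °C → rt
Reagents that add atoms: none
Why: Base-catalysed methanolysis of the C(sp)–Si bond frees the terminal alkyne.

Step 17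
Reactants: 20 3α-acetoxy-1-iodo-4α-methoxycyclohex-1-ene-5β,6β-diol; 26 (3E)-2-methyl-6-methylideneoct-3-en-7-yn-2-ol
Product: 27 (1S,4S,5S,6R)-4,5-dihydroxy-3-[(5E)-7-hydroxy-7-methyl-3-methylideneoct-5-en-1-yn-1-yl]-6-methoxycyclohex-2-en-1-yl acetate (target)
Conditions: Pd(PPh3)4 (5 mol%), CuI (10 mol%), i-Pr2NH (3 equiv), THF (degassed), rt
Reagents that add atoms: none
Why: Sonogashira coupling of a vinyl iodide with a terminal enyne, a reaction type established for iodo-cyclohexenediol derivatives; no stereocentre is touched and the free hydroxyls and the acetate should be tolerated.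

## Compound list

1 | acetylene | C#C | starting material
2 | 2-[(tert-butyldimethylsilyl)oxy]-N-methoxy-N-methylacetamide | CON(C)C(=O)CO[Si](C)(C)C(C)(C)C | starting material
3 | 1,6-bis[(tert-butyldimethylsilyl)oxy]hex-3-yne-2,5-dione | CC(C)(C)[Si](C)(C)OCC(=O)C#CC(=O)CO[Si](C)(C)C(C)(C)C | intermediate
4 | (2S,5S)-1,6-bis[(tert-butyldimethylsilyl)oxy]hex-3-yne-2,5-diol | CC(C)(C)[Si](C)(C)OC[C@@H](O)C#C[C@H](O)CO[Si](C)(C)C(C)(C)C | intermediate
5 | (2S,5S,3Z)-1,6-bis[(tert-butyldimethylsilyl)oxy]hex-3-ene-2,5-diol | CC(C)(C)[Si](C)(C)OC[C@@H](O)/C=C\[C@H](O)CO[Si](C)(C)C(C)(C)C | intermediate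
6 | (2S,5S,3Z)-1,2,5,6-tetrakis[(tert-butyldimethylsilyl)oxy]hex-3-ene | CC(C)(C)[Si](C)(C)OC[C@@H](O[Si](C)(C)C(C)(C)C)/C=C\[C@H](O[Si](C)(C)C(C)(C)C)CO[Si](C)(C)C(C)(C)C | intermediate
7 | (2S,5S,3Z)-2,5-bis[(tert-butyldimethylsilyl)oxy]hex-3-ene-1,6-diol | OC[C@@H](O[Si](C)(C)C(C)(C)C)/C=C\[C@H](O[Si](C)(C)C(C)(C)C)CO | intermediate
8 | (2S,5S,3Z)-2,5-bis[(tert-butyldimethylsilyl)oxy]hex-3-enedial | O=C[C@@H](O[Si](C)(C)C(C)(C)C)/C=C\[C@H](O[Si](C)(C)C(C)(C)C)C=O | intermediate
9 | 3α,6β-bis[(tert-butyldimethylsilyl)oxy]cyclohex-1-ene-4β,5β-diol | C1=C[C@H](O[Si](C)(C)C(C)(C)C)[C@@H](O)[C@@H](O)[C@H]1O[Si](C)(C)C(C)(C)C | intermediate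
10 | cyclic methyl orthoacetate of 9 (4β,5β-O,O-(1-methoxyethylidene)) | C1=C[C@H](O[Si](C)(C)C(C)(C)C)[C@@H](OC(C)(OC)O2)[C@@H]2[C@H]1O[Si](C)(C)C(C)(C)C | intermediate
11 | 4β-acetoxy-5α-bromo-3α,6β-bis[(tert-butyldimethylsilyl)oxy]cyclohex-1-ene (regioisomer from bromide attack at C5) | C1=C[C@H](O[Si](C)(C)C(C)(C)C)[C@@H](OC(C)=O)[C@H](Br)[C@H]1O[Si](C)(C)C(C)(C)C | intermediate
12 | 4β,5β-epoxy-3α,6β-bis[(tert-butyldimethylsilyl)oxy]cyclohex-1-ene | C1=C[C@H](O[Si](C)(C)C(C)(C)C)[C@H]2O[C@H]2[C@H]1O[Si](C)(C)C(C)(C)C | intermediate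
13 | 4β,5β-epoxycyclohex-1-ene-3α,6β-diol | C1=C[C@H](O)[C@H]2O[C@H]2[C@H]1O | intermediate
14 | 4α-methoxycyclohex-1-ene-3α,5β,6β-triol | C1=C[C@H](O)[C@H](OC)[C@@H](O)[C@H]1O | intermediate
15 | 5β,6β-O,O-phenylboronate of 14 | C1=C[C@H](O)[C@H](OC)[C@@H](OB(c2ccccc2)O3)[C@H]13 | intermediate
16 | 3α-acetoxy-4α-methoxycyclohex-1-ene-5β,6β-diyl phenylboronate | C1=C[C@H](OC(C)=O)[C@H](OC)[C@@H](OB(c2ccccc2)O3)[C@H]13 | intermediate
17 | 3α-acetoxy-4α-methoxycyclohex-1-ene-5β,6β-diol | C1=C[C@H](OC(C)=O)[C@H](OC)[C@@H](O)[C@H]1O | intermediate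
18 | 3α-acetoxy-5β-hydroxy-4α-methoxycyclohex-1-en-6-one | C1=C[C@H](OC(C)=O)[C@H](OC)[C@@H](O)C1=O | intermediate
19 | 3α-acetoxy-5β-hydroxy-1-iodo-4α-methoxycyclohex-1-en-6-one | IC1=C[C@H](OC(C)=O)[C@H](OC)[C@@H](O)C1=O | intermediate
20 | 3α-acetoxy-1-iodo-4α-methoxycyclohex-1-ene-5β,6β-diol | IC1=C[C@H](OC(C)=O)[C@H](OC)[C@@H](O)[C@H]1O | intermediate
21 | (E)-2-methyl-4-(4,4,5,5-tetramethyl-1,3,2-dioxaborolan-2-yl)but-3-en-2-ol | CC(C)(O)/C=C/B1OC(C)(C)C(C)(C)O1 | starting material
22 | 2,3-dibromoprop-1-ene | C=C(Br)CBr | starting material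
23 | (3E)-6-bromo-2-methylhepta-3,6-dien-2-ol | C=C(Br)C/C=C/C(C)(C)O | intermediate
24 | ethynyltrimethylsilane | C#C[Si](C)(C)C | starting material
25 | (3E)-2-methyl-6-methylidene-8-(trimethylsilyl)oct-3-en-7-yn-2-ol | C=C(C#C[Si](C)(C)C)C/C=C/C(C)(C)O | intermediate
26 | (3E)-2-methyl-6-methylideneoct-3-en-7-yn-2-ol | C#CC(=C)C/C=C/C(C)(C)O | intermediate
27 | (1S,4S,5S,6R)-4,5-dihydroxy-3-[(5E)-7-hydroxy-7-methyl-3-methylideneoct-5-en-1-yn-1-yl]-6-methoxycyclohex-2-en-1-yl acetate | C=C(C#CC1=C[C@H](OC(C)=O)[C@H](OC)[C@@H](O)[C@H]1O)C/C=C/C(C)(C)O | target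

## Step count and risks

Total steps: 17. Longest linear sequence: 14 (steps 1–13 and 17).

Step 6 (key step). The β,γ-unsaturated α-silyloxy dialdehyde may epimerise or slip into conjugation under the amine of the Swern protocol, and the ketyl may lose the neighbouring silyloxide or be reduced further instead of closing the ring. The fallback sets out from 7 and returns at 9. Dess–Martin periodinane/NaHCO3 oxidises 7 to 8 without amine. A triazolium-derived N-heterocyclic carbene then closes the same C4–C5 bond by an intramolecular benzoin reaction to 3α,6β-bis[(tert-butyldimethylsilyl)oxy]-5-hydroxycyclohex-1-en-4-one F2, a single constitution because the two aldehydes are homotopic. Zn(BH4)2 reduces the ketone under chelation control to the cis-diol. Either carbinol epimer of the ketol leads to 9, because 9 is the only cis-diol.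

Step 1. The doubly activated ynedione may be consumed by conjugate addition of the liberated N,O-dimethylhydroxylamine or of a second acetylide, or the acylation may stop after the first addition. The fallback sets out from 1 and returns at 3. Ethynylenedimagnesium dibromide is added to (tert-butyldimethylsilyloxy)acetaldehyde (2 equiv) to give 1,6-bis[(tert-butyldimethylsilyl)oxy]hex-3-yne-2,5-diol F1 as a mixture of diastereomers. Oxidation of both propargylic alcohols with Dess–Martin periodinane gives 3, which is filtered and taken directly into step 2. Carbonyl addition plus oxidation replaces the direct acylation, and no amine is present when the ynedione forms.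

Step 13. Hydride may be delivered axially, without chelation, to give the trans-5,6-diol, and 1,4-reduction or loss of iodine may compete. The fallback sets out from 19 and returns at 20, with no new compound. It replaces substrate (chelation) control by catalyst control: Corey–Bakshi–Shibata reduction with the (S)-methyl oxazaborolidine and catecholborane at −78 °C. 2-Halo-cycloalkenones are standard substrates for this reduction, and with the iodo-bearing C1 as the large group the catalyst should deliver hydride to the face that places C6–OH β.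

Further compounds
F1 | step 1 | 1,6-bis[(tert-butyldimethylsilyl)oxy]hex-3-yne-2,5-diol (mixture of chiral and meso diastereomers) | CC(C)(C)[Si](C)(C)OCC(O)C#CC(O)CO[Si](C)(C)C(C)(C)C
F2 | step 6 | 3α,6β-bis[(tert-butyldimethylsilyl)oxy]-5β-hydroxycyclohex-1-en-4-one (the 5α epimer serves equally) | C1=C[C@H](O[Si](C)(C)C(C)(C)C)C(=O)[C@@H](O)[C@H]1O[Si](C)(C)C(C)(C)C
F0 | step 13 | none | none
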